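**Retrosynthetic overview**

1. 18 ⇐ 17 (ipso-protodesilylation at C6) ⇐ 15 (C4 alcohol to ketone, then quinone to hydroquinone) ⇐ 14 ⇐ 13 (O4 desilylation, then oxidative demethylation at C8).
2. 13 ⇐ carbene complex 10 + trimethylsilylacetylene 11 + one CO ligand: benzannulation forming C8–C7, C6–C5 and C5–C4a, so ring A (benzenoid) is made last on the finished chiral pyran ring.
3. 10 ⇐ 6 (C6 lithiation, Cr(CO)6, O-methylation) ⇐ 4 (1,2-reduction, silylation).
4. 4 ⇐ aldehyde 1 + diene 2 by catalytic asymmetric hetero-Diels–Alder reaction: ring B (pyran) is made first and C2 is set here.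
5. Feature relied on: ring A (C4a, C5, C6, C7, C8, C8a) has para oxygens on C5 and C8 and hydrogen on C6 and C7, and its C4a–C8a bond is the O1-bearing enol-ether double bond of ring B (O1, C2, C3, C4, C4a, C8a). This is the substitution pattern that an alkenyl(alkoxy)carbene/alkyne/CO benzannulation delivers.

Key step: step 5

**Remarks on the chemistry**

- Aldehyde 1 is taken as a purchased material (it is sold as a pheromone component) and is distilled before use.
- The (S)-BINOL/Ti(OiPr)4 catalyst is assumed to attack the Si face of the unbranched aldehyde, as BINOL–titanium allylations do. This is to be checked on 5 by Mosher ester analysis, and (R)-BINOL is used if the sense proves opposite.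
- O4 is carried as a triisopropylsilyl ether, and the C6 silyl group is kept until the last step, because acid cannot be used while C4 is an o-hydroxybenzylic ether or alcohol.
- Chroman numbering (O1, C2, C3, C4, C4a, C5–C8, C8a) is used for bicyclic compounds and pyran numbering (O1, C2–C6) for monocyclic ones.

**Route**

Step 1
Reactants: 1 (Z)-octadec-13-enal; 2 (E)-1-methoxy-3-(trimethylsilyloxy)buta-1,3-diene
Product: 4 (2R)-2-[(Z)-heptadec-12-enyl]-2,3-dihydro-4H-pyran-4-one, via silyl aldol adduct 3 (not isolated)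
Conditions: (S)-BINOL (20 mol %), Ti(OiPr)4 (10 mol %), 4 Å MS, Et2O, −20 °C; then TFA, CH2Cl2, 0 °C
Reagents that add atoms: none
Why: A BINOL–titanium-catalysed Mukaiyama aldol addition of the diene terminus to the aldehyde, followed by acid-induced cyclisation with loss of methanol (formal hetero-Diels–Alder reaction), should give the dihydropyranone, with the chiral titanium complex directing attack to the Si face of the aldehyde and so setting C2 as R.

Step 2
Reactants: 4 (2R)-2-[(Z)-heptadec-12-enyl]-2,3-dihydro-4H-pyran-4-one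
Product: 5 (2R,4S)-2-[(Z)-heptadec-12-enyl]-3,4-dihydro-2H-pyran-4-ol (2,4-cis)
Conditions: NaBH4, CeCl3·7H2O, MeOH, −78 °C
Reagents that add atoms: none
Why: In this Luche 1,2-reduction hydride should attack the cerium-activated carbonyl along the axial trajectory of the half-chair that holds the C2 chain equatorial, which places the new C4 hydroxyl cis to the chain (4S) and leaves the enol ether untouched.

Step 3
Reactants: 5 (2R,4S)-2-[(Z)-heptadec-12-enyl]-3,4-dihydro-2H-pyran-4-ol
Product: 6 triisopropyl{[(2R,4S)-2-((Z)-heptadec-12-enyl)-3,4-dihydro-2H-pyran-4-yl]oxy}silane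
Conditions: TIPSCl, imidazole, DMAP (cat.), DMF, rt
Reagents that add atoms: triisopropylsilyl chloride, CC(C)[Si](Cl)(C(C)C)C(C)C
Why: Base-mediated O-silylation avoids the acid that would ionise this glycal-type allylic alcohol (Ferrier-type), and the triisopropylsilyl group carries no Si–CH3 group open to competing deprotonation by tert-butyllithium in the next step.

Step 4
Reactants: 6 triisopropyl{[(2R,4S)-2-((Z)-heptadec-12-enyl)-3,4-dihydro-2H-pyran-4-yl]oxy}silane; 7 chromium hexacarbonyl
Product: 10 pentacarbonyl{methoxy[(2R,4S)-2-((Z)-heptadec-12-enyl)-4-(triisopropylsilyloxy)-3,4-dihydro-2H-pyran-6-yl]methylidene}chromium, via C6-lithio dihydropyran 8 (not isolated), via lithium acylchromate 9 (not isolated)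
Conditions: t-BuLi (2 equiv), THF, −78 → 0 °C; Cr(CO)6, THF, −78 °C → rt; Me3OBF4, CH2Cl2, 0 °C → rt
Reagents that add atoms: trimethyloxonium tetrafluoroborate, C[O+](C)C.F[B-](F)(F)F
Why: This is the Fischer carbene synthesis: oxygen-directed α-lithiation of the cyclic enol ether at C6 (as with silyl-protected glycals), addition of the vinyllithium to a carbonyl ligand of zerovalent chromium and O-methylation of the acylate, none of which should touch the isolated Z-alkene, the silyl ether or either stereocentre.

Step 5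
Reactants: 10 pentacarbonyl{methoxy[(2R,4S)-2-((Z)-heptadec-12-enyl)-4-(triisopropylsilyloxy)-3,4-dihydro-2H-pyran-6-yl]methylidene}chromium; 11 trimethylsilylacetylene
Product: 13 (2R,4S)-2-[(Z)-heptadec-12-enyl]-8-methoxy-4-(triisopropylsilyloxy)-6-(trimethylsilyl)chroman-5-ol, via tricarbonylchromium arene complex 12 (not isolated)
Conditions: 11 (2 equiv), THF (0.05 M), 55 °C, sealed tube, argon; then air, Et2O, daylight, rt
Reagents that add atoms: none
Why: Dötz benzannulation: on heating, 10 should dissociate a cis CO ligand and take up the alkyne, whose terminal CH carbon couples with the carbene carbon (C8–C7) to give a vinylcarbene; migration of a CO ligand onto the new carbene carbon then gives a chromium-bound dienylketene (C6–C5), whose ketene carbon closes onto the enol-ether β-carbon (C5–C4a), and tautomerisation gives the phenol as arene complex 12, from which air oxidation releases 13. The closest known reactions are benzannulations of 3,4-dihydro-2H-pyran-6-yl and glycal-derived methoxycarbene chromium complexes with alkynes, which give 8-alkoxychroman-5-ols. The one new ring, ring A, closes by a thermal disrotatory 6π electrocyclisation of the dienylketene on the metal, so the process is overall a [3+2+1] assembly. No stereocentre is created, since C2 and C4 are spectators and the facial chirality of the chromium arene complex vanishes on demetalation. The selectivity required is six-ring formation with CO uptake over five-ring products formed without it, which the chromium centre, the methoxy donor on the carbene carbon, the alkenyl (not aryl) carbene substituent and THF at moderate dilution should all favour, while the unactivated Z-alkene should not be cyclopropanated at 55 °C. Which alkyne carbon bonds to the carbene carbon has no bearing on the outcome, since step 9 leaves hydrogen on both C6 and C7, although steric control should put silicon on C6 next to the new hydroxyl.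

Step 6
Reactants: 13 (2R,4S)-2-[(Z)-heptadec-12-enyl]-8-methoxy-4-(triisopropylsilyloxy)-6-(trimethylsilyl)chroman-5-ol
Product: 14 (2R,4S)-2-[(Z)-heptadec-12-enyl]-8-methoxy-6-(trimethylsilyl)chromane-4,5-diol
Conditions: TBAF, THF, argon, 0 °C → rt; pH 7 buffer
Reagents that add atoms: none
Why: Fluoride-induced silyl ether cleavage (Si–F bond formation) should free O4 in a non-acidic medium that cannot ionise the o-hydroxybenzylic C4–O bond, and the aryl C–Si bond of this electron-rich arene is not expected to be attacked by fluoride at this temperature.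

Step 7
Reactants: 14 (2R,4S)-2-[(Z)-heptadec-12-enyl]-8-methoxy-6-(trimethylsilyl)chromane-4,5-diol
Product: 15 (2R,4S)-2-[(Z)-heptadec-12-enyl]-4-hydroxy-6-(trimethylsilyl)-3,4-dihydro-2H-chromene-5,8-dione
Conditions: (NH4)2Ce(NO3)6 (2.5 equiv), MeCN/H2O 4:1, 0 °C, 10 min
Reagents that add atoms: water, O
Why: Oxidative demethylation of a 4-methoxyphenol by tetravalent cerium (two one-electron oxidations, attack of water at C8, loss of methanol) is fast at 0 °C and should outpace any reaction at the isolated alkene, the secondary alcohol or the C–Si bond.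

Step 8
Reactants: 15 (2R,4S)-2-[(Z)-heptadec-12-enyl]-4-hydroxy-6-(trimethylsilyl)-3,4-dihydro-2H-chromene-5,8-dione
Product: 17 (2R)-2-[(Z)-heptadec-12-enyl]-5,8-dihydroxy-6-(trimethylsilyl)chroman-4-one, via acylquinone 16 (not isolated)
Conditions: Dess–Martin periodinane, CH2Cl2, 0 °C; then EtOAc, aq Na2S2O4, rt
Reagents that add atoms: none
Why: Dess–Martin oxidation of the secondary C4 alcohol followed at once by dithionite reduction of the quinone should give the acylhydroquinone, and because the electrophilic trione is never isolated the time in which it could open by β-elimination across C3–C2 is kept short.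

Step 9
Reactants: 17 (2R)-2-[(Z)-heptadec-12-enyl]-5,8-dihydroxy-6-(trimethylsilyl)chroman-4-one
Product: 18 (2R)-2-[(Z)-heptadec-12-enyl]-5,8-dihydroxychroman-4-one (CNP0081592.1)
Conditions: TFA, CH2Cl2, 0 °C → rt
Reagents that add atoms: none
Why: Ipso-protodesilylation (electrophilic aromatic substitution) should be easy because C6 is ortho to the C5 hydroxyl and para to O1 and the β-silicon effect assists protonation there, under conditions too mild to open the chromanone at C2–O1 or to affect the Z-alkene.

**Compound list**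

1 | (Z)-octadec-13-enal | CCCC/C=C\CCCCCCCCCCCC=O | starting material
2 | (E)-1-methoxy-3-(trimethylsilyloxy)buta-1,3-diene | CO/C=C/C(=C)O[Si](C)(C)C | starting material
3 | (1E,5R,17Z)-1-methoxy-5-(trimethylsilyloxy)docosa-1,17-dien-3-one (silyl aldol adduct, formed in the flask) | CCCC/C=C\CCCCCCCCCCC[C@@H](O[Si](C)(C)C)CC(=O)/C=C/OC | intermediate
4 | (2R)-2-[(Z)-heptadec-12-enyl]-2,3-dihydro-4H-pyran-4-one | CCCC/C=C\CCCCCCCCCCC[C@@H]1CC(=O)C=CO1 | intermediate
5 | (2R,4S)-2-[(Z)-heptadec-12-enyl]-3,4-dihydro-2H-pyran-4-ol | CCCC/C=C\CCCCCCCCCCC[C@@H]1C[C@H](O)C=CO1 | intermediate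
6 | triisopropyl{[(2R,4S)-2-((Z)-heptadec-12-enyl)-3,4-dihydro-2H-pyran-4-yl]oxy}silane | CCCC/C=C\CCCCCCCCCCC[C@@H]1C[C@H](O[Si](C(C)C)(C(C)C)C(C)C)C=CO1 | intermediate
7 | chromium hexacarbonyl | O=C=[Cr](=C=O)(=C=O)(=C=O)(=C=O)=C=O | starting material
8 | [(2R,4S)-2-((Z)-heptadec-12-enyl)-4-(triisopropylsilyloxy)-3,4-dihydro-2H-pyran-6-yl]lithium (formed in the flask) | CCCC/C=C\CCCCCCCCCCC[C@@H]1C[C@H](O[Si](C(C)C)(C(C)C)C(C)C)C=C([Li])O1 | intermediate
9 | lithium pentacarbonyl{[(2R,4S)-2-((Z)-heptadec-12-enyl)-4-(triisopropylsilyloxy)-3,4-dihydro-2H-pyran-6-yl]carbonyl}chromate, zerovalent chromium (formed in the flask) | CCCC/C=C\CCCCCCCCCCC[C@@H]1C[C@H](O[Si](C(C)C)(C(C)C)C(C)C)C=C(O1)C([O-])=[Cr](=C=O)(=C=O)(=C=O)(=C=O)=C=O.[Li+] | intermediate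
10 | pentacarbonyl{methoxy[(2R,4S)-2-((Z)-heptadec-12-enyl)-4-(triisopropylsilyloxy)-3,4-dihydro-2H-pyran-6-yl]methylidene}chromium | CCCC/C=C\CCCCCCCCCCC[C@@H]1C[C@H](O[Si](C(C)C)(C(C)C)C(C)C)C=C(O1)C(OC)=[Cr](=C=O)(=C=O)(=C=O)(=C=O)=C=O | intermediate
11 | trimethylsilylacetylene | C#C[Si](C)(C)C | starting material
12 | tricarbonyl{η6-(2R,4S)-2-[(Z)-heptadec-12-enyl]-8-methoxy-4-(triisopropylsilyloxy)-6-(trimethylsilyl)chroman-5-ol}chromium (formed in the flask; the η6 bond is written as a dot) | CCCC/C=C\CCCCCCCCCCC[C@@H]1C[C@H](O[Si](C(C)C)(C(C)C)C(C)C)c2c(O)c([Si](C)(C)C)cc(OC)c2O1.[Cr](=C=O)(=C=O)=C=O | intermediate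
13 | (2R,4S)-2-[(Z)-heptadec-12-enyl]-8-methoxy-4-(triisopropylsilyloxy)-6-(trimethylsilyl)chroman-5-ol | CCCC/C=C\CCCCCCCCCCC[C@@H]1C[C@H](O[Si](C(C)C)(C(C)C)C(C)C)c2c(O)c([Si](C)(C)C)cc(OC)c2O1 | intermediate
14 | (2R,4S)-2-[(Z)-heptadec-12-enyl]-8-methoxy-6-(trimethylsilyl)chromane-4,5-diol | CCCC/C=C\CCCCCCCCCCC[C@@H]1C[C@H](O)c2c(O)c([Si](C)(C)C)cc(OC)c2O1 | intermediate
15 | (2R,4S)-2-[(Z)-heptadec-12-enyl]-4-hydroxy-6-(trimethylsilyl)-3,4-dihydro-2H-chromene-5,8-dione | CCCC/C=C\CCCCCCCCCCC[C@@H]1C[C@H](O)C2=C(O1)C(=O)C=C([Si](C)(C)C)C2=O | intermediate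
16 | (2R)-2-[(Z)-heptadec-12-enyl]-6-(trimethylsilyl)-2,3-dihydro-4H-chromene-4,5,8-trione (formed in the flask) | CCCC/C=C\CCCCCCCCCCC[C@@H]1CC(=O)C2=C(O1)C(=O)C=C([Si](C)(C)C)C2=O | intermediate
17 | (2R)-2-[(Z)-heptadec-12-enyl]-5,8-dihydroxy-6-(trimethylsilyl)chroman-4-one | CCCC/C=C\CCCCCCCCCCC[C@@H]1CC(=O)c2c(O)c([Si](C)(C)C)cc(O)c2O1 | intermediate
18 | (2R)-2-[(Z)-heptadec-12-enyl]-5,8-dihydroxychroman-4-one (CNP0081592.1) | CCCC/C=C\CCCCCCCCCCC[C@@H]1CC(=O)c2c(O)ccc(O)c2O1 | target

**Step count**

Total steps: 9. Longest linear sequence: 9 steps (1 → 18).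

**Steps most likely to fail**

Step 5 (benzannulation). After alkyne insertion the vinylcarbene may cyclise without taking up CO and give five-membered-ring products. The bulky silyloxy group on C4, next to C4a, may slow the electrocyclic closure so that the ketene is diverted. The electron-rich phenol may also be over-oxidised while chromium is being removed in air. The fallback builds the arene first, closes the pyranone on it and sets C2 by asymmetric conjugate reduction; it sets out from aldehyde 1 and comes back to the route at target 18. Kabbe condensation of 1 with 1-(2-hydroxy-3,6-dimethoxyphenyl)ethanone F1 (a known acetophenone, bought or made from 2,5-dimethoxyphenol; pyrrolidine, toluene, heat) should give racemic 2-[(Z)-heptadec-12-enyl]-5,8-dimethoxychroman-4-one F2. Dehydrogenation with IBX (DMSO/fluorobenzene, 70 °C) should give 2-[(Z)-heptadec-12-enyl]-5,8-dimethoxy-4H-chromen-4-one F3. Copper hydride-catalysed asymmetric 1,4-reduction (Cu(OAc)2, the DTBM-SEGPHOS antipode that delivers the R product, (EtO)2MeSiH, t-BuOH, toluene) should give (2R)-2-[(Z)-heptadec-12-enyl]-5,8-dimethoxychroman-4-one F4. BBr3 (CH2Cl2, −78 → 0 °C) should then cleave both methyl ethers to give 18.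

Step 8 (oxidation to the trione and reduction). The acylquinone may open by β-elimination across C3–C2 with O1 leaving as a hydroxyquinone, which would scramble or destroy C2, or it may add water or acetate before the reductant reaches it. The fallback never places a C4 ketone on a quinone and unmasks the hydroquinone with a Lewis acid instead of by oxidation and reduction; it sets out from diol 14 and comes back at target 18. Selective O-methylation of the phenol (MeI, K2CO3, DMF, rt) should give (2R,4S)-2-[(Z)-heptadec-12-enyl]-5,8-dimethoxy-6-(trimethylsilyl)chroman-4-ol F5. Dess–Martin oxidation should give (2R)-2-[(Z)-heptadec-12-enyl]-5,8-dimethoxy-6-(trimethylsilyl)chroman-4-one F6. Ipso-protodesilylation with TFA (CH2Cl2, 0 °C) should give (2R)-2-[(Z)-heptadec-12-enyl]-5,8-dimethoxychroman-4-one F4, and BBr3 (CH2Cl2, −78 → 0 °C) should give 18.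

Step 4 (carbene complex formation). Lithiation at C6 may be incomplete, surplus tert-butyllithium may attack Cr(CO)6 to give a second acylate, and the crude lithium acylate may then methylate poorly. The fallback generates the organolithium by tin–lithium exchange from a purified stannane instead of by direct deprotonation in the chromium flask; it sets out from 6 and comes back at 8. Lithiation of 6 as before but with a Bu3SnCl quench should give tributyl[(2R,4S)-2-((Z)-heptadec-12-enyl)-4-(triisopropylsilyloxy)-3,4-dihydro-2H-pyran-6-yl]stannane F7, which is purified on triethylamine-washed silica. Treatment with n-BuLi (1.0 equiv, THF, −78 °C) should regenerate 8 free of tert-butyllithium and of deprotonation by-products, and 8 is carried through Cr(CO)6 and Me3OBF4 to 10 as in step 4.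

**Further compounds**

F1 | step 5 | 1-(2-hydroxy-3,6-dimethoxyphenyl)ethanone | CC(=O)c1c(O)c(OC)ccc1OC
F2 | step 5 | rac-2-[(Z)-heptadec-12-enyl]-5,8-dimethoxychroman-4-one | CCCC/C=C\CCCCCCCCCCCC1CC(=O)c2c(OC)ccc(OC)c2O1
F3 | step 5 | 2-[(Z)-heptadec-12-enyl]-5,8-dimethoxy-4H-chromen-4-one | CCCC/C=C\CCCCCCCCCCCC1=CC(=O)c2c(OC)ccc(OC)c2O1
F4 | step 5 | (2R)-2-[(Z)-heptadec-12-enyl]-5,8-dimethoxychroman-4-one | CCCC/C=C\CCCCCCCCCCC[C@@H]1CC(=O)c2c(OC)ccc(OC)c2O1
F5 | step 8 | (2R,4S)-2-[(Z)-heptadec-12-enyl]-5,8-dimethoxy-6-(trimethylsilyl)chroman-4-ol | CCCC/C=C\CCCCCCCCCCC[C@@H]1C[C@H](O)c2c(OC)c([Si](C)(C)C)cc(OC)c2O1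
F6 | step 8 | (2R)-2-[(Z)-heptadec-12-enyl]-5,8-dimethoxy-6-(trimethylsilyl)chroman-4-one | CCCC/C=C\CCCCCCCCCCC[C@@H]1CC(=O)c2c(OC)c([Si](C)(C)C)cc(OC)c2O1
F7 | step 4 | tributyl[(2R,4S)-2-((Z)-heptadec-12-enyl)-4-(triisopropylsilyloxy)-3,4-dihydro-2H-pyran-6-yl]stannane | CCCC/C=C\CCCCCCCCCCC[C@@H]1C[C@H](O[Si](C(C)C)(C(C)C)C(C)C)C=C(O1)[Sn](CCCC)(CCCC)CCCC
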